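**Plan**
The retrosynthesis first cuts the depside ester bond between the ring A carbonyl carbon and the oxygen on ring B C4, then ring B bonds C3–C4 and C5–C6, and last the lactone of a 2-pyrone.
Ring B carries OMe, CO2Me and propyl on three neighbouring carbons (C2, C1, C6), which is the pattern of C4, C5 and C6 of a 4-methoxy-6-propyl-2-pyrone-5-carboxylate, with ring B C3–H as pyrone C3; the remaining pair, C4 (aryl oxygen) and C5 (H), is an O-silylated ethynol unit.
Forward, the pyrone ring is made from methyl 3-oxohexanoate and malonyl dichloride and O-methylated; cycloaddition with triisopropylsilyloxyethyne and loss of CO2 turn it into ring B, and fluoride frees the C4 phenol.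
Ring A is bought as 5-propylresorcinol; formylation, benzylation, oxidation and chlorination give the aroyl chloride, which acylates the ring B phenol, and hydrogenolysis ends the route.
Stereochemistry: the target has no stereocentre; the two bridgehead centres of the transient bicyclic lactone vanish on aromatization.

Key step: step 4

Assumption: the target has no stereogenic element, so its SMILES is read as drawn; ynol ether 7 is taken into step 4 together with the inert ethoxytriisopropylsilane that its preparation co-produces.

Step 1
Reactants: 1 methyl 3-oxohexanoate; 2 malonyl dichloride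
Product: 3 methyl 4-hydroxy-2-oxo-6-propyl-2H-pyran-5-carboxylate
Conditions: neat (1 in slight excess), no base, rt → 60 °C, N2 sweep
Reagents that add atoms: none
Why: Cyclocondensation of a β-keto ester with malonyl dichloride, in which the enol carbon C2 of 1 is acylated by one acid chloride and the ketone enol oxygen then closes the lactone on the other, is the established entry to 4-hydroxy-2-pyrone-5-carboxylates, and the slight excess of 1 should keep 3 from being acylated a second time.

Step 2
Reactants: 3 methyl 4-hydroxy-2-oxo-6-propyl-2H-pyran-5-carboxylate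
Product: 4 methyl 4-methoxy-2-oxo-6-propyl-2H-pyran-5-carboxylate
Conditions: Me2SO4, K2CO3, acetone, reflux
Reagents that add atoms: dimethyl sulfate, COS(=O)(=O)OC
Why: O-alkylation of the acidic vinylogous acid with a hard methylating agent under carbonate conditions is the standard way from 4-hydroxy-6-alkyl-2-pyrones to 4-methoxy-2-pyrones.

Step 3
Reactants: 5 ethyl dibromoacetate
Product: 7 triisopropylsilyloxyethyne, via lithium ethynolate 6 (not isolated)
Conditions: t-BuLi (4 equiv), THF, −78 → 0 °C; then TIPSOTf (2.2 equiv), −78 °C → rt; pentane extraction, bulb-to-bulb distillation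
Reagents that add atoms: triisopropylsilyl trifluoromethanesulfonate, CC(C)[Si](OS(=O)(=O)C(F)(F)F)(C(C)C)C(C)C
Why: Two bromine–lithium exchanges should turn 5 into the α-lithio ester enolate, which expels ethoxide to give ynolate 6 (the ester-dianion cleavage route to ynolates, a lithium–halogen exchange relative of the Kowalski ester homologation), and the bulky silyl triflate silylates 6 on oxygen while its second equivalent caps the ethoxide as inert ethoxytriisopropylsilane.

Step 4
Reactants: 4 methyl 4-methoxy-2-oxo-6-propyl-2H-pyran-5-carboxylate; 7 triisopropylsilyloxyethyne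
Product: 9 methyl 2-methoxy-6-propyl-4-(triisopropylsilyloxy)benzoate, via bridged bicyclic lactone 8 (not isolated)
Conditions: 7 (3 equiv), PhMe, base-washed sealed tube, 120 °C
Reagents that add atoms: none
Why: The electron-poor diene C3=C4–C5=C6 of pyrone 4, whose LUMO is lowered by the lactone carbonyl and the C5 ester, should add the electron-rich alkyne 7 in an inverse-electron-demand (4+2) cycloaddition to give the 2-oxabicyclo[2.2.2]octadienone 8, which sheds CO2 in a cycloreversion at the reaction temperature and so becomes the benzene ring directly. The closest known reaction type is the Diels–Alder/retro-Diels–Alder benzannulation of 2-pyrone-5-carboxylates (coumalates, isodehydroacetates) with ynamines, ketene acetals and alkoxyalkynes. Ring B closes intermolecularly as a six-membered carbocycle from four pyrone carbons and both alkyne carbons, forming ring B bonds C3–C4 and C5–C6 in the one cycloaddition. The only stereogenic atoms formed are the two bridgeheads of 8, and they are lost with CO2, so no stereocontrol is needed. The step needs one regiochemistry, silyloxy carbon para to the ester: the ester at C5 and the lactone carbonyl make pyrone C6 the most electrophilic diene terminus, and the CH carbon of 7 is its nucleophilic end, so CH should bond to C6 and the oxygen-bearing carbon to C3. Excess 7 and moderate heat are meant to offset the deactivating 4-methoxy and 6-propyl groups, and the bulky silyl group slows isomerization of 7 to a silylketene.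

Step 5
Reactants: 9 methyl 2-methoxy-6-propyl-4-(triisopropylsilyloxy)benzoate
Product: 10 methyl 4-hydroxy-2-methoxy-6-propylbenzoate
Conditions: Bu4NF, AcOH, THF, 0 °C
Reagents that add atoms: none
Why: Fluoride cleaves the aryl silyl ether (standard desilylation), and the acetic acid buffer keeps the phenoxide from attacking the methyl ester.

Step 6
Reactants: 11 5-propylresorcinol
Product: 13 2,4-dihydroxy-6-propylbenzaldehyde, via aryl iminium chloride 12 (not isolated)
Conditions: POCl3, DMF, 0 °C → rt; then ice-water, 50 °C
Reagents that add atoms: N,N-dimethylformamide, CN(C)C=O; water, O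
Why: Vilsmeier–Haack formylation of a 5-alkylresorcinol goes to C4, ortho to one hydroxyl and para to the other, in preference to the more hindered C2 between the hydroxyls, as it does with orcinol, and water hydrolyses iminium salt 12 to the aldehyde.

Step 7
Reactants: 13 2,4-dihydroxy-6-propylbenzaldehyde
Product: 14 2,4-bis(benzyloxy)-6-propylbenzaldehyde
Conditions: BnBr (2.5 equiv), K2CO3, DMF, 60 °C
Reagents that add atoms: benzyl bromide, BrCc1ccccc1
Why: Williamson etherification with excess benzyl bromide in warm DMF should alkylate both phenols, including the hydrogen-bonded 2-hydroxyl.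

Step 8
Reactants: 14 2,4-bis(benzyloxy)-6-propylbenzaldehyde
Product: 15 2,4-bis(benzyloxy)-6-propylbenzoic acid
Conditions: NaClO2, NaH2PO4, 2-methyl-2-butene, t-BuOH/THF/H2O, rt
Reagents that add atoms: sodium chlorite, [Na+].[O-]Cl=O
Why: Pinnick oxidation converts a hindered, electron-rich aryl aldehyde into the acid without touching benzyl ethers, the alkene scavenger removing HOCl before it can chlorinate the ring.

Step 9
Reactants: 15 2,4-bis(benzyloxy)-6-propylbenzoic acid
Product: 16 2,4-bis(benzyloxy)-6-propylbenzoyl chloride
Conditions: (COCl)2, DMF (cat.), CH2Cl2, 0 °C → rt; evaporate, use crude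
Reagents that add atoms: oxalyl chloride, O=C(Cl)C(=O)Cl
Why: Acid chloride formation through the chloroiminium species from oxalyl chloride and catalytic DMF is mild enough to spare the benzyl ethers.

Step 10
Reactants: 16 2,4-bis(benzyloxy)-6-propylbenzoyl chloride; 10 methyl 4-hydroxy-2-methoxy-6-propylbenzoate
Product: 17 methyl 4-{[2,4-bis(benzyloxy)-6-propylbenzoyl]oxy}-2-methoxy-6-propylbenzoate
Conditions: Et3N, DMAP (cat.), CH2Cl2, 0 °C → rt
Reagents that add atoms: none
Why: Acylation of a phenol by an aroyl chloride with DMAP as nucleophilic catalyst is the usual depside-forming esterification, and the acidic, unhindered phenol of 10 (para to its ester) should compensate for the di-ortho-substituted acyl donor.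

Step 11
Reactants: 17 methyl 4-{[2,4-bis(benzyloxy)-6-propylbenzoyl]oxy}-2-methoxy-6-propylbenzoate
Product: 18 methyl 4-[(2,4-dihydroxy-6-propylbenzoyl)oxy]-2-methoxy-6-propylbenzoate (CNP0177078.0)
Conditions: H2 (1 atm), 10% Pd/C, EtOAc, rt
Reagents that add atoms: none
Why: Hydrogenolysis of the two benzyl ethers over Pd/C in a non-nucleophilic solvent leaves the aryl ester and the methyl ester intact, as is usual at the end of depside syntheses.

**Compound list**
1 | methyl 3-oxohexanoate | CCCC(=O)CC(=O)OC | starting material
2 | malonyl dichloride | O=C(Cl)CC(=O)Cl | starting material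
3 | methyl 4-hydroxy-2-oxo-6-propyl-2H-pyran-5-carboxylate | CCCC1=C(C(=O)OC)C(O)=CC(=O)O1 | intermediate
4 | methyl 4-methoxy-2-oxo-6-propyl-2H-pyran-5-carboxylate | CCCC1=C(C(=O)OC)C(OC)=CC(=O)O1 | intermediate
5 | ethyl dibromoacetate | CCOC(=O)C(Br)Br | starting material
6 | lithium ethynolate | [Li+].[O-]C#C | intermediate (not isolated)
7 | triisopropylsilyloxyethyne | C#CO[Si](C(C)C)(C(C)C)C(C)C | intermediate
8 | methyl 5-methoxy-3-oxo-1-propyl-8-(triisopropylsilyloxy)-2-oxabicyclo[2.2.2]octa-5,7-diene-6-carboxylate (racemic, no descriptors given) | CCCC12OC(=O)C(C(OC)=C1C(=O)OC)C(O[Si](C(C)C)(C(C)C)C(C)C)=C2 | intermediate (not isolated)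
9 | methyl 2-methoxy-6-propyl-4-(triisopropylsilyloxy)benzoate | CCCc1cc(O[Si](C(C)C)(C(C)C)C(C)C)cc(OC)c1C(=O)OC | intermediate
10 | methyl 4-hydroxy-2-methoxy-6-propylbenzoate | CCCc1cc(O)cc(OC)c1C(=O)OC | intermediate
11 | 5-propylresorcinol (5-propylbenzene-1,3-diol) | CCCc1cc(O)cc(O)c1 | starting material
12 | (2,4-dihydroxy-6-propylbenzylidene)dimethyliminium chloride | CCCc1cc(O)cc(O)c1C=[N+](C)C.[Cl-] | intermediate (not isolated)
13 | 2,4-dihydroxy-6-propylbenzaldehyde | CCCc1cc(O)cc(O)c1C=O | intermediate
14 | 2,4-bis(benzyloxy)-6-propylbenzaldehyde | CCCc1cc(OCc2ccccc2)cc(OCc3ccccc3)c1C=O | intermediate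
15 | 2,4-bis(benzyloxy)-6-propylbenzoic acid | CCCc1cc(OCc2ccccc2)cc(OCc3ccccc3)c1C(=O)O | intermediate
16 | 2,4-bis(benzyloxy)-6-propylbenzoyl chloride | CCCc1cc(OCc2ccccc2)cc(OCc3ccccc3)c1C(=O)Cl | intermediate
17 | methyl 4-{[2,4-bis(benzyloxy)-6-propylbenzoyl]oxy}-2-methoxy-6-propylbenzoate | CCCc1cc(OCc2ccccc2)cc(OCc3ccccc3)c1C(=O)Oc4cc(CCC)c(C(=O)OC)c(OC)c4 | intermediate
18 | methyl 4-[(2,4-dihydroxy-6-propylbenzoyl)oxy]-2-methoxy-6-propylbenzoate (CNP0177078.0) | CCCc1cc(O)cc(O)c1C(=O)Oc1cc(CCC)c(C(=O)OC)c(OC)c1 | target

**Step count**
Total: 11 steps. Longest linear sequence: 6 steps (steps 1, 2, 4, 5, 10, 11 from compound 1; equally steps 6 to 11 from compound 11).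

**Steps most likely to fail**

Step 4, the cycloaddition. The donor-substituted, C6-alkylated pyrone may add too slowly, so that thermal isomerization of the ynol ether to a silylketene, or its oligomerization, outruns the addition. In that case ring B would be taken from the resorcinol series instead, setting out from aldehyde 13 and coming back at phenol 10. Selective benzylation of the non-chelated 4-hydroxyl (BnBr 1 equiv, KHCO3, MeCN, 60 °C) should give 4-(benzyloxy)-2-hydroxy-6-propylbenzaldehyde F1. Methylation of the remaining phenol (MeI, K2CO3, DMF) gives 4-(benzyloxy)-2-methoxy-6-propylbenzaldehyde F2. Pinnick oxidation (NaClO2, NaH2PO4, 2-methyl-2-butene) gives 4-(benzyloxy)-2-methoxy-6-propylbenzoic acid F3, and esterification (MeI, K2CO3, DMF) gives methyl 4-(benzyloxy)-2-methoxy-6-propylbenzoate F4. Hydrogenolysis (H2, Pd/C, EtOAc) then gives 10, and steps 10 and 11 follow unchanged.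

Step 3, the ynol ether. Deprotonation of the acidic C–H of 5 may compete with bromine–lithium exchange, silylation of the unhindered ynolate may occur at carbon to give a silylketene, and the volatile, moisture-sensitive product may be lost on isolation. The two-carbon partner would then be changed to a ketene acetal at the carboxylic acid oxidation level, setting out from pyrone 4 and coming back at phenol 10. 1,1-Bis(trimethylsilyloxy)ethene F5 is made from commercial trimethylsilyl acetate with LiN(i-Pr)2 and Me3SiCl in THF at −78 °C. Heated with 4 in toluene, it should add with the same orientation (CH2 to pyrone C6) to give methyl 5-methoxy-3-oxo-1-propyl-8,8-bis(trimethylsilyloxy)-2-oxabicyclo[2.2.2]oct-5-ene-6-carboxylate F6. Loss of CO2 gives methyl 6-methoxy-2-propyl-4,4-bis(trimethylsilyloxy)cyclohexa-1,5-diene-1-carboxylate F7, and elimination of trimethylsilanol aromatizes it to methyl 2-methoxy-6-propyl-4-(trimethylsilyloxy)benzoate F8. Dilute aqueous HCl in the work-up hydrolyses the silyl ether to 10, so step 5 is not needed.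

Step 1, the pyrone condensation. A second acylation of the 4-hydroxypyrone by malonyl dichloride and acid-promoted degradation by the HCl released may consume the product. The pyrone would then be built in two stages, setting out from keto ester 1 and coming back at pyrone 3. C-acylation of the magnesium enolate of 1 with methyl 3-chloro-3-oxopropanoate (MgCl2, pyridine, CH2Cl2, 0 °C → rt) gives dimethyl 2-butanoyl-3-oxopentanedioate F9. Heating F9 (xylene, TsOH cat., 130 °C) closes the lactone by attack of the butanoyl enol oxygen on the distal ester with loss of methanol, giving 3.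

**Further compounds**
F1 | step 4 | 4-(benzyloxy)-2-hydroxy-6-propylbenzaldehyde | CCCc1cc(OCc2ccccc2)cc(O)c1C=O
F2 | step 4 | 4-(benzyloxy)-2-methoxy-6-propylbenzaldehyde | CCCc1cc(OCc2ccccc2)cc(OC)c1C=O
F3 | step 4 | 4-(benzyloxy)-2-methoxy-6-propylbenzoic acid | CCCc1cc(OCc2ccccc2)cc(OC)c1C(=O)O
F4 | step 4 | methyl 4-(benzyloxy)-2-methoxy-6-propylbenzoate | CCCc1cc(OCc2ccccc2)cc(OC)c1C(=O)OC
F5 | step 3 | 1,1-bis(trimethylsilyloxy)ethene | C=C(O[Si](C)(C)C)O[Si](C)(C)C
F6 | step 3 | methyl 5-methoxy-3-oxo-1-propyl-8,8-bis(trimethylsilyloxy)-2-oxabicyclo[2.2.2]oct-5-ene-6-carboxylate (racemic) | CCCC12OC(=O)C(C(OC)=C1C(=O)OC)C(O[Si](C)(C)C)(O[Si](C)(C)C)C2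
F7 | step 3 | methyl 6-methoxy-2-propyl-4,4-bis(trimethylsilyloxy)cyclohexa-1,5-diene-1-carboxylate | CCCC1=C(C(=O)OC)C(OC)=CC(O[Si](C)(C)C)(O[Si](C)(C)C)C1
F8 | step 3 | methyl 2-methoxy-6-propyl-4-(trimethylsilyloxy)benzoate | CCCc1cc(O[Si](C)(C)C)cc(OC)c1C(=O)OC
F9 | step 1 | dimethyl 2-butanoyl-3-oxopentanedioate | CCCC(=O)C(C(=O)OC)C(=O)CC(=O)OC
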